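**Plan**
1. Locants O1 and C2–C8a refer to the 2,2-dimethylchromanone unit (arene = ring B, pyranone = ring D). Rings A and C are the flavanone part, and its stereocentre is written C2(C).
2. Cuts: first the bond C6–C2(C), made forward by aryl transfer to a chromone. Then bond C2–C3 in ring D is cut, with C2 tied back to the phenol oxygen on C8 (O8).
3. Enabling feature: O8–C8–C8a–O1–C2(Me)2 is a hidden five-membered 2,2-dimethyl-1,3-dioxole (catechol acetonide). The acyl carbon C4 sits on C4a, the other ortho position of O1. Ring D can therefore be grown from the dioxole ring by moving C2 from O8 to the enol carbon C3.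
4. Forward order: catechol acetonide, ortho-lithiation/acetylation, enol silane, then ring expansion from five to six members. The expansion makes C2–C3, keeps the tertiary aryl ether, tells the two catechol oxygens apart and parks the silyl helper on O8. Then follow C6–H borylation, union with the preformed rings A/C, and deprotection.
5. Stereochemistry: the only stereocentre, C2(C) (S), is set in the union step by a rhodium catalyst with an (S)-biaryl bisphosphine. It is kept by non-basic deprotections.

Key step: step 3

Assumption: 5,7-dihydroxychromone (9) is taken as purchasable, and the sense of induction of the (S)-ligand is taken from its behaviour with cyclic enones, so the configuration of 11 would be checked by circular dichroism.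

**Step 1**
Reactants: 1 2,2-dimethyl-1,3-benzodioxole (catechol acetonide)
Product: 3 1-(2,2-dimethyl-1,3-benzodioxol-4-yl)ethan-1-one, via aryllithium 2 (not isolated)
Conditions: n-BuLi, TMEDA, Et2O, 0 °C to rt; MeC(O)N(OMe)Me, −78 to 0 °C; H2O
Reagents that add atoms: N-methoxy-N-methylacetamide, CC(=O)N(C)OC; n-butyllithium, [Li]CCCC (lithium of 2 only)
Why: Directed ortho-metalation removes the C4–H next to a ketal oxygen, and the Weinreb ketone synthesis stops at the methyl ketone because the chelated tetrahedral adduct survives until the quench.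

**Step 2**
Reactants: 3 1-(2,2-dimethyl-1,3-benzodioxol-4-yl)ethan-1-one
Product: 4 tert-butyl{[1-(2,2-dimethyl-1,3-benzodioxol-4-yl)ethenyl]oxy}dimethylsilane (silyl enol ether of 3)
Conditions: TBSOTf (1.1 equiv), Et3N (1.5 equiv), CH2Cl2, 0 °C; pentane extraction, short basic alumina plug
Reagents that add atoms: tert-butyldimethylsilyl trifluoromethanesulfonate, CC(C)(C)[Si](C)(C)OS(=O)(=O)C(F)(F)F
Why: Standard soft enolisation of an aryl methyl ketone to its silyl enol ether, in which only one enolisable position exists and the excess of amine over triflate leaves no free Lewis acid to touch the ketal.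

**Step 3**
Reactants: 4 tert-butyl{[1-(2,2-dimethyl-1,3-benzodioxol-4-yl)ethenyl]oxy}dimethylsilane
Product: 6 8-(tert-butyldimethylsilyloxy)-2,2-dimethylchroman-4-one, via oxocarbenium triflate 5 (not isolated)
Conditions: TBSOTf (10 mol %), 2,6-di-tert-butyl-4-methylpyridine (5 mol %), CH2Cl2 (0.02 M), −40 °C to rt; Et3N, aq NaHCO3
Reagents that add atoms: tert-butyldimethylsilyl trifluoromethanesulfonate, CC(C)(C)[Si](C)(C)OS(=O)(=O)C(F)(F)F (catalytic silyl carrier: its silyl group ends on O8 and it is re-formed from the enol silyl group, so the net change is an isomerisation)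
Why: Proposed new method: the silyl triflate silylates the dioxole oxygen O8, the C2–O8 bond ionises to the aryloxy-stabilised oxocarbenium ion 5 (cationic O1=C2Me2, O8 now a silyl ether), the terminal enol carbon C3 adds to C2, and the silyloxycarbenium ion formed at C4 hands its silyl group to triflate, which gives the ketone and returns the catalyst, so that the five-membered ring O1–C2–O8–C8–C8a is expanded to the six-membered ring O1–C2–C3–C4–C4a–C8a in a net isomerisation. The closest known reaction types are the silyl-triflate-catalysed Mukaiyama aldol addition of enol silanes to ketals and the Petasis–Ferrier rearrangement, which runs through the same oxocarbenium/enolate pair but without change of ring size; a catechol ketal as the cation source has not been shown. Ring D closes in the 6-(enolendo)-endo-trig mode, and twisting of the cation and of the ortho-substituted enol silane out of the arene plane gives the half-chair needed for overlap. No stereocentre is formed. The selectivity needed is between the two ketal C–O bonds: ionisation of C2–O1 is reversible and unproductive because its cation could reach C3 only through a meta-bridged ring, so the material should drain through the C2–O8 ionisation. Absence of free amine, a trace of hindered pyridine as proton trap and high dilution are meant to suppress proton loss to the isopropenyl ether, protodesilylation and intermolecular addition, and the trade of a ketal C–O bond for a C–C bond supplies the driving force.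

**Step 4**
Reactants: 6 8-(tert-butyldimethylsilyloxy)-2,2-dimethylchroman-4-one
Product: 8 [8-(tert-butyldimethylsilyloxy)-2,2-dimethyl-4-oxochroman-6-yl]boronic acid, via pinacol boronate 7 (not isolated)
Conditions: [Ir(OMe)(cod)]2 (1.5 mol %), 4,4'-di-tert-butyl-2,2'-bipyridine (3 mol %), B2pin2 (1.0 equiv), THF, 65 °C; evaporate; NaIO4, NH4OAc, acetone–H2O, rt
Reagents that add atoms: bis(pinacolato)diboron, CC1(C)OB(OC1(C)C)B1OC(C)(C)C(C)(C)O1; water, O
Why: Iridium-catalysed aromatic C–H borylation is governed by sterics, so in the 1,2,3-trisubstituted arene of 6 only C6–H reacts (C5–H lies next to the acyl carbon, C7–H next to the bulky silyl ether), and periodate cleavage of the pinacol then frees the boronic acid in a near-neutral medium that the aryl silyl ether tolerates.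

**Step 5**
Reactants: 9 5,7-dihydroxy-4H-chromen-4-one
Product: 10 5,7-bis(benzyloxy)-4H-chromen-4-one
Conditions: BnBr (2.5 equiv), K2CO3 (3 equiv), DMF, 60 °C
Reagents that add atoms: benzyl bromide, BrCc1ccccc1
Why: Williamson ether synthesis, in which warming with excess bromide also alkylates the hydrogen-bonded 5-OH, whose masking keeps it from chelating rhodium in step 6.

**Step 6**
Reactants: 8 [8-(tert-butyldimethylsilyloxy)-2,2-dimethyl-4-oxochroman-6-yl]boronic acid; 10 5,7-bis(benzyloxy)-4H-chromen-4-one
Product: 11 (2S)-5,7-bis(benzyloxy)-2-[8-(tert-butyldimethylsilyloxy)-2,2-dimethyl-4-oxochroman-6-yl]chroman-4-one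
Conditions: [Rh(OH)(cod)]2 (1.5 mol %), (S)-(6,6'-dimethoxybiphenyl-2,2'-diyl)bis[bis(3,4,5-trifluorophenyl)phosphine] (3.3 mol %, premixed), toluene–H2O, 20–30 °C
Reagents that add atoms: none
Why: Hayashi–Miyaura asymmetric 1,4-addition, a reaction type established for chromones: the aryl–rhodium species carrying the twofold-symmetric (S)-bisphosphine should bind the C2=C3 bond of 10 with the benzo-fused carbonyl half in an open quadrant and insert at the Re face of C2(C), the same spatial sense in which (S)-biaryl bisphosphines give (S)-3-arylcyclohexanones, which sets (2S), while the electron-poor ligand, the neutral medium and the low temperature hold back ring opening of the rhodium enolate and a second addition to the ketones.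

**Step 7**
Reactants: 11 (2S)-5,7-bis(benzyloxy)-2-[8-(tert-butyldimethylsilyloxy)-2,2-dimethyl-4-oxochroman-6-yl]chroman-4-one
Product: 12 (2S)-5,7-bis(benzyloxy)-2-(8-hydroxy-2,2-dimethyl-4-oxochroman-6-yl)chroman-4-one
Conditions: KHF2 (3 equiv), MeOH–THF, rt
Reagents that add atoms: none
Why: Fluoride cleavage of a phenolic silyl ether with the weakly acidic bifluoride salt removes the silyl helper, spares the benzyl ethers and avoids the basic medium in which a flavanone opens to its chalcone and racemises.

**Step 8**
Reactants: 12 (2S)-5,7-bis(benzyloxy)-2-(8-hydroxy-2,2-dimethyl-4-oxochroman-6-yl)chroman-4-one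
Product: 13 (2S)-5,7-dihydroxy-2-(8-hydroxy-2,2-dimethyl-4-oxochroman-6-yl)chroman-4-one (target)
Conditions: H2 (1 atm), Pd/C (10 wt % Pd), EtOAc–MeOH, rt
Reagents that add atoms: none
Why: Catalytic hydrogenolysis of aryl benzyl ethers under neutral conditions should be faster than reduction of the aryl ketones or cleavage of the cyclic benzylic C2(C)–O bond, so the (2S) centre stays untouched.

**Compound list**
1 | 2,2-dimethyl-1,3-benzodioxole | CC1(C)Oc2ccccc2O1 | starting material
2 | (2,2-dimethyl-1,3-benzodioxol-4-yl)lithium | [Li]c1cccc2OC(C)(C)Oc12 | intermediate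
3 | 1-(2,2-dimethyl-1,3-benzodioxol-4-yl)ethan-1-one | CC(=O)c1cccc2OC(C)(C)Oc12 | intermediate
4 | tert-butyl{[1-(2,2-dimethyl-1,3-benzodioxol-4-yl)ethenyl]oxy}dimethylsilane | C=C(O[Si](C)(C)C(C)(C)C)c1cccc2OC(C)(C)Oc12 | intermediate
5 | {2-[1-(tert-butyldimethylsilyloxy)ethenyl]-6-(tert-butyldimethylsilyloxy)phenyl}(propan-2-ylidene)oxonium triflate | C=C(O[Si](C)(C)C(C)(C)C)c1cccc(O[Si](C)(C)C(C)(C)C)c1[O+]=C(C)C.[O-]S(=O)(=O)C(F)(F)F | intermediate
6 | 8-(tert-butyldimethylsilyloxy)-2,2-dimethylchroman-4-one | CC1(C)CC(=O)c2cccc(O[Si](C)(C)C(C)(C)C)c2O1 | intermediate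
7 | 8-(tert-butyldimethylsilyloxy)-2,2-dimethyl-6-(4,4,5,5-tetramethyl-1,3,2-dioxaborolan-2-yl)chroman-4-one | CC1(C)CC(=O)c2cc(B3OC(C)(C)C(C)(C)O3)cc(O[Si](C)(C)C(C)(C)C)c2O1 | intermediate
8 | [8-(tert-butyldimethylsilyloxy)-2,2-dimethyl-4-oxochroman-6-yl]boronic acid | CC1(C)CC(=O)c2cc(B(O)O)cc(O[Si](C)(C)C(C)(C)C)c2O1 | intermediate
9 | 5,7-dihydroxy-4H-chromen-4-one | O=c1ccoc2cc(O)cc(O)c12 | starting material
10 | 5,7-bis(benzyloxy)-4H-chromen-4-one | O=c1ccoc2cc(OCc3ccccc3)cc(OCc3ccccc3)c12 | intermediate
11 | (2S)-5,7-bis(benzyloxy)-2-[8-(tert-butyldimethylsilyloxy)-2,2-dimethyl-4-oxochroman-6-yl]chroman-4-one | CC1(C)CC(=O)c2cc([C@@H]3CC(=O)c4c(OCc5ccccc5)cc(OCc5ccccc5)cc4O3)cc(O[Si](C)(C)C(C)(C)C)c2O1 | intermediate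
12 | (2S)-5,7-bis(benzyloxy)-2-(8-hydroxy-2,2-dimethyl-4-oxochroman-6-yl)chroman-4-one | CC1(C)CC(=O)c2cc([C@@H]3CC(=O)c4c(OCc5ccccc5)cc(OCc5ccccc5)cc4O3)cc(O)c2O1 | intermediate
13 | (2S)-5,7-dihydroxy-2-(8-hydroxy-2,2-dimethyl-4-oxochroman-6-yl)chroman-4-one | CC1(C)CC(=O)c2cc([C@@H]3CC(=O)c4c(O)cc(O)cc4O3)cc(O)c2O1 | target

**Total step count:** 8.
**Longest linear sequence:** 7 (steps 1, 2, 3, 4, 6, 7, 8).

**Steps most likely to fail**

Step 3 (Proposed new method). The cation may lose a proton or acetone, or the enol silane may be protodesilylated, faster than the C2–C3 closure. The fallback uses known chemistry, sets out from 3 and returns at 6.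
- The ketal of 3 is hydrolysed (TFA–H2O, rt) to 1-(2,3-dihydroxyphenyl)ethan-1-one F1.
- Kabbe condensation of F1 with acetone and pyrrolidine (MeOH, reflux, N2) should give 8-hydroxy-2,2-dimethylchroman-4-one F2. Only the hydroxyl ortho to the acyl group can close the oxa-Michael ring.
- Silylation (TBSCl, imidazole, DMF) gives 6.

Step 6. Insertion into the electron-rich chromone may be slow enough for protodeboronation to win. Facial selectivity may be poor, or the rhodium enolate may open to the chalcone. The fallback replaces asymmetric catalysis by resolution, sets out from 8 and 10 and returns at 11.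
- The more reactive ligand-free [Rh(OH)(cod)]2 in dioxane–H2O at 50 °C should give racemic 5,7-bis(benzyloxy)-2-[8-(tert-butyldimethylsilyloxy)-2,2-dimethyl-4-oxochroman-6-yl]chroman-4-one F3.
- F3 is separated by preparative chromatography on a polysaccharide chiral stationary phase into 11 and (2R)-5,7-bis(benzyloxy)-2-[8-(tert-butyldimethylsilyloxy)-2,2-dimethyl-4-oxochroman-6-yl]chroman-4-one F4.

Step 4. The borane by-product may reduce the C4 ketone, or borylation may occur beside the silyl ether. The fallback places a halogen before the ring expansion, sets out from 3 and returns at 7.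
- NBS in MeCN should brominate 3 at the only position that is para to a ring oxygen and meta to the acetyl group. This gives 1-(6-bromo-2,2-dimethyl-1,3-benzodioxol-4-yl)ethan-1-one F5.
- TBSOTf/Et3N gives tert-butyl{[1-(6-bromo-2,2-dimethyl-1,3-benzodioxol-4-yl)ethenyl]oxy}dimethylsilane F6.
- Ring expansion as in step 3 gives 6-bromo-8-(tert-butyldimethylsilyloxy)-2,2-dimethylchroman-4-one F7.
- Miyaura borylation (PdCl2(dppf), B2pin2, KOAc, dioxane, 85 °C) gives 7, which enters the periodate stage of step 4.

**Further compounds**
F1 | step 3 | 1-(2,3-dihydroxyphenyl)ethan-1-one | CC(=O)c1cccc(O)c1O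
F2 | step 3 | 8-hydroxy-2,2-dimethylchroman-4-one | CC1(C)CC(=O)c2cccc(O)c2O1
F3 | step 6 | racemic 5,7-bis(benzyloxy)-2-[8-(tert-butyldimethylsilyloxy)-2,2-dimethyl-4-oxochroman-6-yl]chroman-4-one | CC1(C)CC(=O)c2cc(C3CC(=O)c4c(OCc5ccccc5)cc(OCc5ccccc5)cc4O3)cc(O[Si](C)(C)C(C)(C)C)c2O1
F4 | step 6 | (2R)-5,7-bis(benzyloxy)-2-[8-(tert-butyldimethylsilyloxy)-2,2-dimethyl-4-oxochroman-6-yl]chroman-4-one | CC1(C)CC(=O)c2cc([C@H]3CC(=O)c4c(OCc5ccccc5)cc(OCc5ccccc5)cc4O3)cc(O[Si](C)(C)C(C)(C)C)c2O1
F5 | step 4 | 1-(6-bromo-2,2-dimethyl-1,3-benzodioxol-4-yl)ethan-1-one | CC(=O)c1cc(Br)cc2OC(C)(C)Oc12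
F6 | step 4 | tert-butyl{[1-(6-bromo-2,2-dimethyl-1,3-benzodioxol-4-yl)ethenyl]oxy}dimethylsilane | C=C(O[Si](C)(C)C(C)(C)C)c1cc(Br)cc2OC(C)(C)Oc12
F7 | step 4 | 6-bromo-8-(tert-butyldimethylsilyloxy)-2,2-dimethylchroman-4-one | CC1(C)CC(=O)c2cc(Br)cc(O[Si](C)(C)C(C)(C)C)c2O1
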